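**Plan**

- Retrosynthesis (labdane numbering): the C15 acetate and the C8=C17 methylene come off last, then one C4 methyl is removed to leave a C3=C4 alkene. C1–C2 and C5–C10 are then cut together, followed by C8–C9 (allylboration) and C12–C13 (Grignard addition).
- Enabling feature: ring A (C1–C2–C3–C4–C5–C10) is a cyclohexane whose quaternary C10 carries a methyl and whose C4 can hold a C3=C4 bond. It is therefore the Diels–Alder adduct of the diene C2=C3–C4(CH3)=C5 and the isopropenyl unit C10(CH3)=C1, with the four ring B carbons C6–C9 as tether (a 1,7,9-decatriene).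
- Forward order: the side chain C11–C16 is built as a (Z)-allylboronate and joined to a C2–C8 dienal to give the acyclic triene. Rings A and B then form together in one thermal cycloaddition, followed by the C4 methyl, C8 ketone, C17 methylene, deprotection and C15 acetate.
- Stereochemistry: C14 comes from methyl (S)-glycerate acetonide and C13 from a chelation-controlled Grignard addition. C9 and a temporary C8 carbinol are set by catalyst-controlled syn-allylboration. C5 and C10 arise in the cycloaddition, relayed from C8/C9 through the chair of the tether; C8 is oxidised away afterwards.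

Key step: step 10

Remark: labdane numbering (C1–C20) is used for the atoms of all intermediates.
Assumption: the (S)-configured phosphoric acid of step 9 is taken to send the allyl group to the Si face of the aldehyde; if the sense is the reverse, its enantiomer is used.
Assumption: the formaldehyde N-sulfonylhydrazone of step 11 is used as its methanesulfonyl compound (made from paraformaldehyde and methanesulfonohydrazide).

**Route**

Step 1
Reactants: 1 methyl (4S)-2,2-dimethyl-1,3-dioxolane-4-carboxylate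
Product: 3 1-[(4S)-2,2-dimethyl-1,3-dioxolan-4-yl]ethan-1-one, via Weinreb amide 2 (not isolated)
Conditions: MeNH(OMe)·HCl, iPrMgCl, THF, −20 °C; then MeMgBr, −20 to 0 °C; aq. NH4Cl
Reagents that add atoms: N,O-dimethylhydroxylamine hydrochloride, CNOC.Cl (enters 2 only); methylmagnesium bromide, C[Mg]Br
Why: Weinreb ketone synthesis in one flask: the chloromagnesium amide aminolyses the ester, and the chelated adduct of 2 with MeMgBr gives the ketone only on work-up, so over-addition is excluded and the α-alkoxy C14 centre from the chiral pool stays intact at low temperature.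

Step 2
Reactants: 3 1-[(4S)-2,2-dimethyl-1,3-dioxolan-4-yl]ethan-1-one; 4 5-bromo-2-methylpent-2-ene
Product: 7 triethyl{[(2S)-2-[(4S)-2,2-dimethyl-1,3-dioxolan-4-yl]-6-methylhept-5-en-2-yl]oxy}silane, via Grignard reagent 5 (not isolated), via bromomagnesium alkoxide 6 (not isolated)
Conditions: 4, Mg, Et2O, 35 °C; then 3, Et2O, −78 °C; then Et3SiOTf, 2,6-lutidine, −78 to 0 °C
Reagents that add atoms: magnesium, [Mg] (enters 5 and 6 only); triethylsilyl trifluoromethanesulfonate, CC[Si](CC)(CC)OS(=O)(=O)C(F)(F)F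
Why: Chelation-controlled (Cram chelate) Grignard addition: magnesium bridges the carbonyl oxygen and the ring oxygen on C14, the alkyl group enters anti to the C15 methylene and sets C13 as (S); the tertiary alkoxide is silylated in the same flask so that no free hydroxyl can add to the alkene in step 3.

Step 3
Reactants: 7 triethyl{[(2S)-2-[(4S)-2,2-dimethyl-1,3-dioxolan-4-yl]-6-methylhept-5-en-2-yl]oxy}silane
Product: 8 {[(2S,5RS)-5-chloro-2-[(4S)-2,2-dimethyl-1,3-dioxolan-4-yl]-6-methylhept-6-en-2-yl]oxy}triethylsilane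
Conditions: Ca(OCl)2, CO2 (solid), CH2Cl2–H2O, 0 °C
Reagents that add atoms: hypochlorous acid, OCl, made in the flask from calcium hypochlorite, [Ca+2].[O-]Cl.[O-]Cl
Why: Ene-type allylic chlorination of the trisubstituted alkene by HOCl (chloronium ion at the prenyl terminus, loss of a methyl proton) puts chlorine on C9 and moves the double bond to C10=C1; the C–Cl centre forms as a mixture that is erased in step 4.

Step 4
Reactants: 8 {[(2S,5RS)-5-chloro-2-[(4S)-2,2-dimethyl-1,3-dioxolan-4-yl]-6-methylhept-6-en-2-yl]oxy}triethylsilane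
Product: 9 triethyl{[(2S,4E)-2-[(4S)-2,2-dimethyl-1,3-dioxolan-4-yl]-6-methylhepta-4,6-dien-2-yl]oxy}silane
Conditions: KOtBu, THF, 0 to 23 °C
Reagents that add atoms: none
Why: E2 dehydrochlorination with a hindered base can only take a hydrogen from C11 (C10 is sp2), which gives the conjugated (E)-2-methyl-1,3-diene.

Step 5
Reactants: 9 triethyl{[(2S,4E)-2-[(4S)-2,2-dimethyl-1,3-dioxolan-4-yl]-6-methylhepta-4,6-dien-2-yl]oxy}silane
Product: 10 2-[(2Z,6S)-6-[(4S)-2,2-dimethyl-1,3-dioxolan-4-yl]-2-methyl-6-[(triethylsilyl)oxy]hept-2-en-1-yl]-4,4,5,5-tetramethyl-1,3,2-dioxaborolane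
Conditions: pinacolborane, Ni(cod)2 (cat.), PCy3 (cat.), toluene, 23 °C
Reagents that add atoms: pinacolborane, CC1(C)OBOC1(C)C
Why: Nickel-catalysed 1,4-hydroboration of a 1,3-diene: the s-cis diene binds zerovalent nickel, hydrogen goes to the substituted terminus C11 and boron to the CH2 terminus C1, and the η3-allyl intermediate fixes the new C9=C10 bond as (Z).

Step 6
Reactants: 11 methyl 4-oxobutanoate; 12 2-(triphenyl-λ5-phosphanylidene)propanal
Product: 13 methyl (4E)-5-methyl-6-oxohex-4-enoate
Conditions: CH2Cl2, 23 to 40 °C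
Reagents that add atoms: none
Why: Wittig olefination with a stabilised ylide is chemoselective for the aldehyde over the ester and gives the (E)-trisubstituted enal (chain trans to CHO), which is the diene geometry needed in step 10.

Step 7
Reactants: 13 methyl (4E)-5-methyl-6-oxohex-4-enoate
Product: 14 methyl (4E)-5-methylhepta-4,6-dienoate
Conditions: Ph3PCH3Br, KOtBu, THF, −78 to 0 °C
Reagents that add atoms: methyltriphenylphosphonium bromide, C[P+](c1ccccc1)(c1ccccc1)c1ccccc1.[Br-]
Why: Wittig methylenation of the enal carbonyl at low temperature (the aldehyde reacts far faster than the ester) completes the (E)-diene without touching the C4=C5 geometry.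

Step 8
Reactants: 14 methyl (4E)-5-methylhepta-4,6-dienoate
Product: 15 (4E)-5-methylhepta-4,6-dienal
Conditions: iBu2AlH, CH2Cl2, −78 °C; aq. Rochelle salt
Reagents that add atoms: none
Why: Partial reduction of a methyl ester by iBu2AlH at −78 °C stops at the aluminium hemiacetal, which releases the aldehyde on work-up.

Step 9
Reactants: 10 2-[(2Z,6S)-6-[(4S)-2,2-dimethyl-1,3-dioxolan-4-yl]-2-methyl-6-[(triethylsilyl)oxy]hept-2-en-1-yl]-4,4,5,5-tetramethyl-1,3,2-dioxaborolane; 15 (4E)-5-methylhepta-4,6-dienal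
Product: 16 (3E,7R,8R,11S)-11-[(4S)-2,2-dimethyl-1,3-dioxolan-4-yl]-3-methyl-8-(prop-1-en-2-yl)-11-[(triethylsilyl)oxy]dodeca-1,3-dien-7-ol
Conditions: (S)-3,3′-bis(2,4,6-triisopropylphenyl)-1,1′-binaphthyl-2,2′-diyl hydrogen phosphate (5 mol %), 4 Å molecular sieves, toluene, −30 °C; aqueous work-up
Reagents that add atoms: none
Why: Chiral phosphoric acid-catalysed allylboration through a closed six-membered chair transition state: the (Z)-γ-substituted boronate gives the syn relation of the C8 hydroxyl and the C9 side chain, and the acid, hydrogen-bonded to a boronate oxygen, directs addition to the Si face of 15, so C8 (R) and C9 (R) are set together.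

Step 10
Reactants: 16 (3E,7R,8R,11S)-11-[(4S)-2,2-dimethyl-1,3-dioxolan-4-yl]-3-methyl-8-(prop-1-en-2-yl)-11-[(triethylsilyl)oxy]dodeca-1,3-dien-7-ol
Product: 17 (1R,2R,4aS,8aS)-1-{(3S)-3-[(4S)-2,2-dimethyl-1,3-dioxolan-4-yl]-3-[(triethylsilyl)oxy]butyl}-5,8a-dimethyl-1,2,3,4,4a,7,8,8a-octahydronaphthalen-2-ol
Conditions: toluene (0.01 M), 2,6-di-tert-butyl-4-methylphenol (trace), sealed tube, 195 °C
Reagents that add atoms: none
Why: Thermal intramolecular Diels–Alder reaction of a 1,7,9-decatriene (type 1): the diene C2=C3–C4=C5 adds suprafacially across the isopropenyl bond C10=C1 in a concerted, asynchronous [π4s+π2s] transition state, the closest known reaction type being the thermal cyclisation of 2,8-dimethyl-1,7,9-decatrienes to angular-methyl Δ3-octalins of the eudesmane class. Ring A closes as the cyclohexene of the cycloaddition (both new bonds C1–C2 and C5–C10 lie in it, boat-like), and ring B closes through the C5–C10 bond alone as a six-membered chair made of the tether C6–C9, with C1 exocyclic to it. C10 and C5 arise together: the tether-exo (anti) arrangement gives the trans ring fusion with the C10 methyl and H-5 both axial, and their absolute sense follows from C9 and C8, because only one face of the dienophile lets the side chain and the hydroxyl both sit equatorial on the chair. The step needs one diastereoface and trans over cis fusion; the face is secured by these two equatorial tether substituents from step 9. The trans fusion is expected to be favoured because either cis transition state must place the fully substituted tether carbon C9 endo under the diene or the methyl-bearing diene arm axial on ring B, whereas the trans one puts only the C10 methyl endo; the cis-fused isomer is the by-product to be removed. The (E) geometry of C4=C5 is required for C5 to reach C10, and the tether fixes a regiochemistry that the intermolecular reaction would not give.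

Step 11
Reactants: 17 (1R,2R,4aS,8aS)-1-{(3S)-3-[(4S)-2,2-dimethyl-1,3-dioxolan-4-yl]-3-[(triethylsilyl)oxy]butyl}-5,8a-dimethyl-1,2,3,4,4a,7,8,8a-octahydronaphthalen-2-ol
Product: 19 (1R,2R,4aS,8aS)-1-{(3S)-3-[(4S)-2,2-dimethyl-1,3-dioxolan-4-yl]-3-[(triethylsilyl)oxy]butyl}-5,5,8a-trimethyldecahydronaphthalen-2-ol, via sulfonylhydrazide 18 (not isolated)
Conditions: CH2=N–NHSO2CH3, Fe(acac)3 (cat.), PhSiH3, THF–MeOH, 23 °C; then MeOH, 60 °C
Reagents that add atoms: formaldehyde methanesulfonylhydrazone, C=NNS(C)(=O)=O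
Why: Metal-hydride hydrogen-atom-transfer hydromethylation: the iron hydride from Fe(acac)3 and PhSiH3 delivers H to C3 (Markovnikov), the tertiary C4 radical adds to the C=N carbon of the hydrazone, and warming in MeOH expels sulfinate and N2 from 18 to leave the second methyl; C4 becomes C(CH3)2, so no stereocentre arises, and the ring alkene is the only alkene present.

Step 12
Reactants: 19 (1R,2R,4aS,8aS)-1-{(3S)-3-[(4S)-2,2-dimethyl-1,3-dioxolan-4-yl]-3-[(triethylsilyl)oxy]butyl}-5,5,8a-trimethyldecahydronaphthalen-2-ol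
Product: 20 (1R,4aS,8aS)-1-{(3S)-3-[(4S)-2,2-dimethyl-1,3-dioxolan-4-yl]-3-[(triethylsilyl)oxy]butyl}-5,5,8a-trimethyloctahydronaphthalen-2(1H)-one
Conditions: Dess–Martin periodinane, pyridine, CH2Cl2, 0 to 23 °C
Reagents that add atoms: none
Why: Dess–Martin oxidation of the secondary alcohol under buffered conditions removes the temporary C8 stereocentre; C9, now α to the ketone, already holds the equatorial (thermodynamic) configuration, and the silyl ether and acetonide are inert.

Step 13
Reactants: 20 (1R,4aS,8aS)-1-{(3S)-3-[(4S)-2,2-dimethyl-1,3-dioxolan-4-yl]-3-[(triethylsilyl)oxy]butyl}-5,5,8a-trimethyloctahydronaphthalen-2(1H)-one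
Product: 21 {[(2S)-2-[(4S)-2,2-dimethyl-1,3-dioxolan-4-yl]-4-[(1S,4aS,8aS)-5,5,8a-trimethyl-2-methylidenedecahydronaphthalen-1-yl]butan-2-yl]oxy}triethylsilane
Conditions: Ph3PCH3Br, KOtBu, toluene, 90 °C
Reagents that add atoms: methyltriphenylphosphonium bromide, C[P+](c1ccccc1)(c1ccccc1)c1ccccc1.[Br-]
Why: Wittig methylenation of the hindered C8 ketone with excess ylide at elevated temperature; any enolisation returns C9 to the more stable equatorial side-chain isomer, which is the one required.

Step 14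
Reactants: 21 {[(2S)-2-[(4S)-2,2-dimethyl-1,3-dioxolan-4-yl]-4-[(1S,4aS,8aS)-5,5,8a-trimethyl-2-methylidenedecahydronaphthalen-1-yl]butan-2-yl]oxy}triethylsilane
Product: 22 (2S,3S)-3-methyl-5-[(1S,4aS,8aS)-5,5,8a-trimethyl-2-methylidenedecahydronaphthalen-1-yl]pentane-1,2,3-triol
Conditions: AcOH–THF–H2O (3:1:1), 45 °C
Reagents that add atoms: none
Why: Mild acid hydrolysis cleaves the terminal acetonide and the tertiary triethylsilyl ether together, and the weak acid should not protonate the 1,1-disubstituted C8=C17 bond, so no 8,13-ether forms.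

Step 15
Reactants: 22 (2S,3S)-3-methyl-5-[(1S,4aS,8aS)-5,5,8a-trimethyl-2-methylidenedecahydronaphthalen-1-yl]pentane-1,2,3-triol
Product: 23 (2S,3S)-2,3-dihydroxy-3-methyl-5-[(1S,4aS,8aS)-5,5,8a-trimethyl-2-methylidenedecahydronaphthalen-1-yl]pentyl acetate
Conditions: AcCl, 2,4,6-collidine, CH2Cl2, −78 °C
Reagents that add atoms: acetyl chloride, CC(Cl)=O
Why: Kinetically selective O-acylation of the primary C15 hydroxyl beside the secondary C14 and tertiary C13 hydroxyls with AcCl and a hindered pyridine base at low temperature.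

**Compound list**

1 | methyl (4S)-2,2-dimethyl-1,3-dioxolane-4-carboxylate | COC(=O)[C@@H]1COC(C)(C)O1 | starting material
2 | (4S)-N-methoxy-N,2,2-trimethyl-1,3-dioxolane-4-carboxamide (Weinreb amide) | CON(C)C(=O)[C@@H]1COC(C)(C)O1 | intermediate
3 | 1-[(4S)-2,2-dimethyl-1,3-dioxolan-4-yl]ethan-1-one | CC(=O)[C@@H]1COC(C)(C)O1 | intermediate
4 | 5-bromo-2-methylpent-2-ene | CC(C)=CCCBr | starting material
5 | (4-methylpent-3-en-1-yl)magnesium bromide | CC(C)=CCC[Mg]Br | intermediate
6 | bromomagnesium (2S)-2-[(4S)-2,2-dimethyl-1,3-dioxolan-4-yl]-6-methylhept-5-en-2-olate | CC(C)=CCC[C@](C)(O[Mg]Br)[C@@H]1COC(C)(C)O1 | intermediate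
7 | triethyl{[(2S)-2-[(4S)-2,2-dimethyl-1,3-dioxolan-4-yl]-6-methylhept-5-en-2-yl]oxy}silane | CC(C)=CCC[C@](C)(O[Si](CC)(CC)CC)[C@@H]1COC(C)(C)O1 | intermediate
8 | {[(2S,5RS)-5-chloro-2-[(4S)-2,2-dimethyl-1,3-dioxolan-4-yl]-6-methylhept-6-en-2-yl]oxy}triethylsilane (both C9 epimers) | C=C(C)C(Cl)CC[C@](C)(O[Si](CC)(CC)CC)[C@@H]1COC(C)(C)O1 | intermediate
9 | triethyl{[(2S,4E)-2-[(4S)-2,2-dimethyl-1,3-dioxolan-4-yl]-6-methylhepta-4,6-dien-2-yl]oxy}silane | C=C(C)/C=C/C[C@](C)(O[Si](CC)(CC)CC)[C@@H]1COC(C)(C)O1 | intermediate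
10 | 2-[(2Z,6S)-6-[(4S)-2,2-dimethyl-1,3-dioxolan-4-yl]-2-methyl-6-[(triethylsilyl)oxy]hept-2-en-1-yl]-4,4,5,5-tetramethyl-1,3,2-dioxaborolane | CC1(C)OB(C/C(C)=C\CC[C@](C)(O[Si](CC)(CC)CC)[C@@H]2COC(C)(C)O2)OC1(C)C | intermediate
11 | methyl 4-oxobutanoate | COC(=O)CCC=O | starting material
12 | 2-(triphenyl-λ5-phosphanylidene)propanal | CC(C=O)=P(c1ccccc1)(c1ccccc1)c1ccccc1 | starting material
13 | methyl (4E)-5-methyl-6-oxohex-4-enoate | COC(=O)CC/C=C(\C)C=O | intermediate
14 | methyl (4E)-5-methylhepta-4,6-dienoate | COC(=O)CC/C=C(\C)C=C | intermediate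
15 | (4E)-5-methylhepta-4,6-dienal | O=CCC/C=C(\C)C=C | intermediate
16 | (3E,7R,8R,11S)-11-[(4S)-2,2-dimethyl-1,3-dioxolan-4-yl]-3-methyl-8-(prop-1-en-2-yl)-11-[(triethylsilyl)oxy]dodeca-1,3-dien-7-ol | O[C@H](CC/C=C(\C)C=C)[C@H](CC[C@](C)(O[Si](CC)(CC)CC)[C@@H]1COC(C)(C)O1)C(C)=C | intermediate
17 | (1R,2R,4aS,8aS)-1-{(3S)-3-[(4S)-2,2-dimethyl-1,3-dioxolan-4-yl]-3-[(triethylsilyl)oxy]butyl}-5,8a-dimethyl-1,2,3,4,4a,7,8,8a-octahydronaphthalen-2-ol (trans-fused, 8α-OH, Δ3) | O[C@@H]1CC[C@H]2C(C)=CCC[C@]2(C)[C@H]1CC[C@](C)(O[Si](CC)(CC)CC)[C@@H]3COC(C)(C)O3 | intermediate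
18 | sulfonylhydrazide: 19 in which one C4 methyl (the equatorial, α one) is CH2–NH–NH–SO2CH3 | O[C@@H]1CC[C@H]2[C@](C)(CNNS(C)(=O)=O)CCC[C@]2(C)[C@H]1CC[C@](C)(O[Si](CC)(CC)CC)[C@@H]3COC(C)(C)O3 | intermediate
19 | (1R,2R,4aS,8aS)-1-{(3S)-3-[(4S)-2,2-dimethyl-1,3-dioxolan-4-yl]-3-[(triethylsilyl)oxy]butyl}-5,5,8a-trimethyldecahydronaphthalen-2-ol | O[C@@H]1CC[C@H]2C(C)(C)CCC[C@]2(C)[C@H]1CC[C@](C)(O[Si](CC)(CC)CC)[C@@H]3COC(C)(C)O3 | intermediate
20 | (1R,4aS,8aS)-1-{(3S)-3-[(4S)-2,2-dimethyl-1,3-dioxolan-4-yl]-3-[(triethylsilyl)oxy]butyl}-5,5,8a-trimethyloctahydronaphthalen-2(1H)-one | O=C1CC[C@H]2C(C)(C)CCC[C@]2(C)[C@H]1CC[C@](C)(O[Si](CC)(CC)CC)[C@@H]3COC(C)(C)O3 | intermediate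
21 | {[(2S)-2-[(4S)-2,2-dimethyl-1,3-dioxolan-4-yl]-4-[(1S,4aS,8aS)-5,5,8a-trimethyl-2-methylidenedecahydronaphthalen-1-yl]butan-2-yl]oxy}triethylsilane | C=C1CC[C@H]2C(C)(C)CCC[C@]2(C)[C@H]1CC[C@](C)(O[Si](CC)(CC)CC)[C@@H]3COC(C)(C)O3 | intermediate
22 | (2S,3S)-3-methyl-5-[(1S,4aS,8aS)-5,5,8a-trimethyl-2-methylidenedecahydronaphthalen-1-yl]pentane-1,2,3-triol | C=C1CC[C@H]2C(C)(C)CCC[C@]2(C)[C@H]1CC[C@](C)(O)[C@@H](O)CO | intermediate
23 | (2S,3S)-2,3-dihydroxy-3-methyl-5-[(1S,4aS,8aS)-5,5,8a-trimethyl-2-methylidenedecahydronaphthalen-1-yl]pentyl acetate, i.e. (13S,14S)-labd-8(17)-ene-13,14,15-triol 15-acetate | C=C1CC[C@H]2C(C)(C)CCC[C@]2(C)[C@H]1CC[C@](C)(O)[C@@H](O)COC(C)=O | target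

**Step count and risks**

Total step count: 15. Longest linear sequence: 12 steps (steps 1–5 and 9–15).

Steps most likely to fail:

Step 10. The unactivated 1,1-disubstituted dienophile may cyclise slowly, and a tether-endo transition state may compete, which would erode the trans ring fusion. The fallback activates the dienophile as an (E)-nitroalkene and masks the diene meanwhile; it sets out from ester 14 (with boronate 10) and comes back at 17. Cheletropic addition of SO2 to 14 (liquid SO2, hydroquinone, sealed tube, 25 °C) gives the sulfolene ester F1. Reduction with iBu2AlH at −78 °C gives the sulfolene aldehyde F2. Allylboration with 10 under the conditions of step 9 gives the masked homoallylic alcohol F3. Radical nitration of the isopropenyl group (AgNO2, 2,2,6,6-tetramethylpiperidin-1-oxyl, 4 Å molecular sieves, 1,2-dichloroethane, 70 °C) gives the (E)-nitroalkene F4. Heating in toluene over NaHCO3 at 115 °C extrudes SO2, and the freed diene should add at once to the nitroalkene, whose endo preference (nitro trans to the tether) is the known way to trans-fused decalins with an angular methyl; this gives the nitro-octalinol F5. Radical denitration (Bu3SnH, azobisisobutyronitrile, toluene, 110 °C) returns to 17. The sulfolene carbon in F1 to F4 is a mixture of both configurations, which disappears with the SO2.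

Step 9. The phosphoric acid may discriminate the aldehyde faces poorly with a β,γ-disubstituted boronate, which would lower the control of C8 and C9. The fallback replaces the boron chemistry by a catalytic enantioselective Nozaki–Hiyama–Kishi allylation; it sets out from chloride 8 and aldehyde 15 and comes back at 16. Treatment with CrCl2 (cat.), a chiral bis(oxazolinyl)carbazole ligand, Mn powder and Me3SiCl in THF, with desilylation on work-up, should give, whatever the allyl geometry, the anti homoallylic alcohol F6 (C9 as required, C8 epimeric). Mitsunobu inversion at C8 (4-nitrobenzoic acid, PPh3, diisopropyl azodicarboxylate) gives the 4-nitrobenzoate F7, and methanolysis (K2CO3, MeOH) returns to 16.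

Step 11. Hydrogen-atom transfer to the hindered ring alkene may be slow, or the tertiary C4 radical may be reduced instead of being captured by the hydrazone. The fallback brings in the second methyl as a cyclopropane methylene; it sets out from 17 and comes back at 19. Simmons–Smith cyclopropanation (Et2Zn, CH2I2, CH2Cl2, 0 °C), expected on the α face away from the axial C10 methyl, gives the 3,4-methano compound F8. Hydrogenolysis of the less substituted cyclopropane bond C3–CH2 (H2, PtO2, AcOH buffered with NaOAc, 25 °C) opens it to the gem-dimethyl group and returns to 19.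

Further compounds
F1 | step 10 | methyl 3-(3-methyl-1,1-dioxido-2,5-dihydrothiophen-2-yl)propanoate | COC(=O)CCC1C(C)=CCS1(=O)=O
F2 | step 10 | 3-(3-methyl-1,1-dioxido-2,5-dihydrothiophen-2-yl)propanal | O=CCCC1C(C)=CCS1(=O)=O
F3 | step 10 | (3R,4R,7S)-7-[(4S)-2,2-dimethyl-1,3-dioxolan-4-yl]-1-(3-methyl-1,1-dioxido-2,5-dihydrothiophen-2-yl)-4-(prop-1-en-2-yl)-7-[(triethylsilyl)oxy]octan-3-ol (sulfolene-masked 16) | O[C@H](CCC1C(C)=CCS1(=O)=O)[C@H](CC[C@](C)(O[Si](CC)(CC)CC)[C@@H]2COC(C)(C)O2)C(C)=C
F4 | step 10 | F3 with the isopropenyl group converted into an (E)-1-nitroprop-1-en-2-yl group | O[C@H](CCC1C(C)=CCS1(=O)=O)[C@H](CC[C@](C)(O[Si](CC)(CC)CC)[C@@H]2COC(C)(C)O2)/C(C)=C/[N+](=O)[O-]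
F5 | step 10 | 1β-nitro derivative of 17 (nitro on C1, cis to the C10 methyl, trans-fused) | O[C@@H]1CC[C@H]2C(C)=CC[C@@H]([N+](=O)[O-])[C@]2(C)[C@H]1CC[C@](C)(O[Si](CC)(CC)CC)[C@@H]3COC(C)(C)O3
F6 | step 9 | (3E,7S,8R,11S)-11-[(4S)-2,2-dimethyl-1,3-dioxolan-4-yl]-3-methyl-8-(prop-1-en-2-yl)-11-[(triethylsilyl)oxy]dodeca-1,3-dien-7-ol (C8 epimer of 16) | O[C@@H](CC/C=C(\C)C=C)[C@H](CC[C@](C)(O[Si](CC)(CC)CC)[C@@H]1COC(C)(C)O1)C(C)=C
F7 | step 9 | 4-nitrobenzoate of 16 | O=C(O[C@H](CC/C=C(\C)C=C)[C@H](CC[C@](C)(O[Si](CC)(CC)CC)[C@@H]1COC(C)(C)O1)C(C)=C)c1ccc(cc1)[N+](=O)[O-]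
F8 | step 11 | 3α,4α-methano derivative of 17 (cyclopropane across C3–C4, methyl on C4) | O[C@@H]1CC[C@H]2[C@]4(C)C[C@@H]4CC[C@]2(C)[C@H]1CC[C@](C)(O[Si](CC)(CC)CC)[C@@H]3COC(C)(C)O3
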